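**Retrosynthetic overview**
- The target is reached by two successive axial C–C substitutions on a 3,6-dimethoxy-1,2-dioxane: CH2CO2H at C3 (silyl ketene acetal) and ethyl at C6 (Et3Al), both steered by the equatorial C4-ethyl group.
- The 3,6-dimethoxy-1,2-dioxane comes from a Co/O2 oxidative ring expansion of a 2-silyloxycyclobutanol (O–O from O2), followed by acid/MeOH equilibration to the diaxial bis-peroxyketal.
- The cyclobutanol comes from the side-chain alkyllithium and a (2R,3S)-3-ethyl-2-silyloxycyclobutanone, made by chiral-base desymmetrisation of 3-ethylcyclobutanone and Rubottom oxidation.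
- The side-chain iodide comes from two Zr-catalysed asymmetric carboaluminations (ethyl, then methyl) on hex-1-ene and vinyl bromide.
- Ring order: the cyclobutane is bought; the 1,2-dioxane is the only ring formed (step 7).

Assumptions: 3-ethylcyclobutan-1-one is a catalogue compound; (−)-(NMI)2ZrCl2 is taken to give (R)-2-alkylalkyl alanes and the (R,R)-lithium amide to give (S)-9, so the antipodal catalyst or base is used if either sense proves opposite; all 1,2-dioxanes are numbered as the target (C3 bears the acetic acid chain, C6 is quaternary).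

**Route**

Step 1
Reactants: 1 hex-1-ene; 2 vinyl bromide (bromoethene)
Product: 4 (S)-4-ethyloct-1-ene, via alane 3 (not isolated)
Conditions: Et3Al, (+)-(NMI)2ZrCl2 (5 mol%), CH2Cl2, 0 °C to rt; evaporate; Zn(OTf)2, DMF, 70 °C; then 2, Pd(DPEphos)Cl2 (3 mol%), DIBAL-H (6 mol%), DMF, rt
Reagents that add atoms: triethylaluminium CC[Al](CC)CC
Why: Zr-catalysed asymmetric carboalumination (ZACA) adds Et and Al across one face of the terminal alkene under control of the chiral zirconocene (sets the future C10, about 90% ee), and the alkylalane is vinylated in the same pot by Al-to-Zn transmetalation and Pd-catalysed Negishi coupling.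

Step 2
Reactants: 4 (S)-4-ethyloct-1-ene
Product: 6 (2S,4S)-4-ethyl-2-methyloctan-1-ol, via alane 5 (not isolated)
Conditions: Me3Al, (+)-(NMI)2ZrCl2 (5 mol%), MAO (10 mol%), CH2Cl2, 0 °C to rt; O2, 0 °C; aq. HCl; chromatography
Reagents that add atoms: trimethylaluminium C[Al](C)C; dioxygen O=O
Why: a second ZACA reaction (methylalumination) with the same catalyst antipode sets the future C8 and the C–Al bond is oxidised with retention, the stereo-errors of both ZACA steps ending up as diastereomers that are removed at this alcohol stage.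

Step 3
Reactants: 6 (2S,4S)-4-ethyl-2-methyloctan-1-ol
Product: 7 (2S,4S)-4-ethyl-1-iodo-2-methyloctane
Conditions: I2, PPh3, imidazole, CH2Cl2, 0 °C to rt
Reagents that add atoms: iodine II
Why: Appel iodination is an SN2 displacement at the primary carbon and leaves both stereocentres untouched.

Step 4
Reactants: 8 3-ethylcyclobutan-1-one
Product: 9 (S)-triethyl[(3-ethylcyclobut-1-en-1-yl)oxy]silane
Conditions: Li (R,R)-bis(1-phenylethyl)amide (from the amine and n-BuLi), TESCl (in situ quench), THF, −100 °C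
Reagents that add atoms: chlorotriethylsilane CC[Si](Cl)(CC)CC
Why: enantioselective deprotonation of a prochiral ketone by a chiral lithium amide (precedented for 3-substituted cyclobutanones) distinguishes the two enantiotopic α-CH2 groups and so makes the ethyl-bearing carbon (future C4) a stereocentre, any minor enantiomer later becoming a separable diastereomer once the side chain is attached.

Step 5
Reactants: 9 (S)-triethyl[(3-ethylcyclobut-1-en-1-yl)oxy]silane
Product: 11 (2R,3S)-3-ethyl-2-[(triethylsilyl)oxy]cyclobutan-1-one, via silyloxy epoxide 10 (not isolated)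
Conditions: DMDO (acetone), CH2Cl2, −78 to 0 °C; then rt
Reagents that add atoms: dimethyldioxirane CC1(C)OO1
Why: Rubottom oxidation, in which epoxidation anti to the ethyl group and ring opening of the silyloxy oxirane with O-to-O silyl shift give the trans α-silyloxy ketone, whose new C–O centre is only a temporary handle and is erased later.

Step 6
Reactants: 7 (2S,4S)-4-ethyl-1-iodo-2-methyloctane; 11 (2R,3S)-3-ethyl-2-[(triethylsilyl)oxy]cyclobutan-1-one
Product: 13 (2R,3S)-3-ethyl-1-[(2S,4S)-4-ethyl-2-methyloctyl]-2-[(triethylsilyl)oxy]cyclobutan-1-ol (C1 epimers), via alkyllithium 12 (not isolated)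
Conditions: 7, t-BuLi (2.1 equiv), Et2O/pentane, −78 °C; then 11, −78 °C; H2O quench at −78 °C
Reagents that add atoms: none
Why: iodine–lithium exchange followed by 1,2-addition of the primary alkyllithium to the strained, poorly enolisable cyclobutanone, the carbinol configuration and any vicinal O-to-O silyl migration being harmless because both oxygenated carbons become ketal carbons in step 7.

Step 7
Reactants: 13 (2R,3S)-3-ethyl-1-[(2S,4S)-4-ethyl-2-methyloctyl]-2-[(triethylsilyl)oxy]cyclobutan-1-ol
Product: 15 (3R,4S,6R)-4-ethyl-6-[(2S,4S)-4-ethyl-2-methyloctyl]-3,6-dimethoxy-1,2-dioxane, via dioxanol 14 (not isolated)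
Conditions: Co(acac)2 (20 mol%), O2 (1 atm), MeCN, 40 °C; then MeOH/CH2Cl2 (1:4), CSA (10 mol%), 0 °C to rt
Reagents that add atoms: dioxygen O=O; methanol CO
Why: cobalt-catalysed aerobic oxidative ring expansion of a cyclobutanol (alkoxyl radical, β-scission of the strained C1–C2 bond toward the α-silyloxy radical, O2 capture, closure of the hydroperoxide on the new ketone) builds the 1,2-dioxane, and acid-catalysed transketalisation then equilibrates both anomeric centres to the bis-peroxyketal with both OMe axial (double anomeric effect) and the C4-ethyl and side chain equatorial, C4 itself not being touched.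

Step 8
Reactants: 15 (3R,4S,6R)-4-ethyl-6-[(2S,4S)-4-ethyl-2-methyloctyl]-3,6-dimethoxy-1,2-dioxane
Product: 16 (3R,4S,6R)-4,6-diethyl-6-[(2S,4S)-4-ethyl-2-methyloctyl]-3-methoxy-1,2-dioxane
Conditions: Et3Al (2.5 equiv), CH2Cl2/hexane, −78 to −40 °C; aq. Rochelle salt
Reagents that add atoms: triethylaluminium CC[Al](CC)CC
Why: Proposed new method: C-ethylation of a cyclic tertiary peroxyketal by a trialkylaluminium, in which Et3Al binds and ionises the axial C6–OMe (tertiary, so faster than the secondary C3 acetal) to a contact ion pair of the half-chair 1,2-dioxan-6-ylium (peroxycarbenium) ion and [Et3Al–OMe]−, and the ate complex returns ethyl to the same axial face, which is also the stereoelectronically favoured chair-like trajectory with C4-ethyl pseudo-equatorial and anti to the axial C3–OMe, so that ethyl ends up axial (6R) and the side chain equatorial; the closest known reaction types are the retentive R3Al alkylation of acetals and of glycosyl or trioxane-lactol donors and the Lewis-acid-mediated addition of silyl nucleophiles to peroxycarbenium ions.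

Step 9
Reactants: 17 trimethylsilyl acetate
Product: 18 1,1-bis(trimethylsilyloxy)ethene (ketene bis(trimethylsilyl) acetal)
Conditions: LDA, THF, −78 °C; TMSCl, −78 °C to rt; distil
Reagents that add atoms: chlorotrimethylsilane C[Si](C)(C)Cl
Why: O-silylation of the lithium enolate of the silyl ester gives the bis-silyl ketene acetal (standard enolate trapping).

Step 10
Reactants: 16 (3R,4S,6R)-4,6-diethyl-6-[(2S,4S)-4-ethyl-2-methyloctyl]-3-methoxy-1,2-dioxane; 18 1,1-bis(trimethylsilyloxy)ethene
Product: 20 2-[(3S,4S,6R)-4,6-diethyl-6-[(2S,4S)-4-ethyl-2-methyloctyl]-1,2-dioxan-3-yl]acetic acid, via silyl ester 19 (not isolated)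
Conditions: TMSOTf (20 mol%), CH2Cl2, −78 °C; then aq. citric acid work-up
Reagents that add atoms: none
Why: Mukaiyama-type addition of a silyl ketene acetal to a peroxycarbenium ion, in which TMSOTf ionises the C3 peroxyacetal and the nucleophile attacks the half-chair (locked by the C6 quaternary centre with the side chain equatorial and by the pseudo-equatorial C4-ethyl) along the axial chair-like trajectory to give the 3,4-cis (3S) product, the silyl ester being hydrolysed on work-up.

**Compound list**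
1 | hex-1-ene | C=CCCCC | starting material
2 | vinyl bromide (bromoethene) | C=CBr | starting material
3 | [(2S)-2-ethylhexyl]diethylaluminium | CCCC[C@H](CC)C[Al](CC)CC | intermediate
4 | (S)-4-ethyloct-1-ene | CCCC[C@H](CC)CC=C | intermediate
5 | [(2S,4S)-4-ethyl-2-methyloctyl]dimethylaluminium | CCCC[C@H](CC)C[C@H](C)C[Al](C)C | intermediate
6 | (2S,4S)-4-ethyl-2-methyloctan-1-ol | CCCC[C@H](CC)C[C@H](C)CO | intermediate
7 | (2S,4S)-4-ethyl-1-iodo-2-methyloctane | CCCC[C@H](CC)C[C@H](C)CI | intermediate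
8 | 3-ethylcyclobutan-1-one | CCC1CC(=O)C1 | starting material
9 | (S)-triethyl[(3-ethylcyclobut-1-en-1-yl)oxy]silane | CC[Si](CC)(CC)OC1=C[C@@H](CC)C1 | intermediate
10 | (1R,3S,4R)-3-ethyl-1-[(triethylsilyl)oxy]-5-oxabicyclo[2.1.0]pentane (epoxide anti to ethyl) | CC[Si](CC)(CC)O[C@]12C[C@H](CC)[C@H]1O2 | intermediate
11 | (2R,3S)-3-ethyl-2-[(triethylsilyl)oxy]cyclobutan-1-one (trans) | O=C1C[C@H](CC)[C@H]1O[Si](CC)(CC)CC | intermediate
12 | [(2R,4S)-4-ethyl-2-methyloctyl]lithium (same spatial arrangement as 7; the C2 descriptor changes because Li ranks below C) | CCCC[C@H](CC)C[C@H](C)C[Li] | intermediate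
13 | (2R,3S)-3-ethyl-1-[(2S,4S)-4-ethyl-2-methyloctyl]-2-[(triethylsilyl)oxy]cyclobutan-1-ol (C1 epimers) | CCCC[C@H](CC)C[C@H](C)CC1(O)C[C@H](CC)[C@H]1O[Si](CC)(CC)CC | intermediate
14 | (4S)-4-ethyl-6-[(2S,4S)-4-ethyl-2-methyloctyl]-3-[(triethylsilyl)oxy]-1,2-dioxan-6-ol (C3 and C6 epimers) | CCCC[C@H](CC)C[C@H](C)CC1(O)C[C@H](CC)C(O[Si](CC)(CC)CC)OO1 | intermediate
15 | (3R,4S,6R)-4-ethyl-6-[(2S,4S)-4-ethyl-2-methyloctyl]-3,6-dimethoxy-1,2-dioxane | CCCC[C@H](CC)C[C@H](C)C[C@]1(OC)C[C@H](CC)[C@H](OC)OO1 | intermediate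
16 | (3R,4S,6R)-4,6-diethyl-6-[(2S,4S)-4-ethyl-2-methyloctyl]-3-methoxy-1,2-dioxane | CCCC[C@H](CC)C[C@H](C)C[C@]1(CC)C[C@H](CC)[C@H](OC)OO1 | intermediate
17 | trimethylsilyl acetate | CC(=O)O[Si](C)(C)C | starting material
18 | 1,1-bis(trimethylsilyloxy)ethene | C=C(O[Si](C)(C)C)O[Si](C)(C)C | intermediate
19 | trimethylsilyl 2-[(3S,4S,6R)-4,6-diethyl-6-[(2S,4S)-4-ethyl-2-methyloctyl]-1,2-dioxan-3-yl]acetate | CCCC[C@H](CC)C[C@H](C)C[C@]1(CC)C[C@H](CC)[C@H](CC(=O)O[Si](C)(C)C)OO1 | intermediate
20 | 2-[(3S,4S,6R)-4,6-diethyl-6-[(2S,4S)-4-ethyl-2-methyloctyl]-1,2-dioxan-3-yl]acetic acid | CCCC[C@H](CC)C[C@H](C)C[C@]1(CC)C[C@H](CC)[C@H](CC(=O)O)OO1 | target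

**Step count**
Total steps: 10. Longest linear sequence: 7 steps (1, 2, 3, 6, 7, 8, 10).

**Three steps most likely to fail**

Step 8 (the proposed new ethylation). Et3Al may reduce the O–O bond, deliver β-hydride instead of ethyl, or also attack C3. The fallback uses known chemistry, sets out from 15 and returns at 16. Trimethyl(vinyloxy)silane with TMSOTf (cat., CH2Cl2, −78 °C), a known Mukaiyama-type substitution of peroxyketals with the same axial preference, gives 2-[(3R,4S,6R)-4-ethyl-6-[(2S,4S)-4-ethyl-2-methyloctyl]-3-methoxy-1,2-dioxan-6-yl]acetaldehyde F3. TsNHNH2 (MeOH, rt) converts it to N'-{2-[(3R,4S,6R)-4-ethyl-6-[(2S,4S)-4-ethyl-2-methyloctyl]-3-methoxy-1,2-dioxan-6-yl]ethylidene}-4-methylbenzenesulfonohydrazide F4. Catecholborane (CHCl3, 0 °C) followed by NaOAc·3H2O removes the oxygen function and leaves the ethyl group of 16.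

Step 7 (ring expansion and ketalisation). Cobalt may dehydrate the secondary α-silyloxy hydroperoxide, and the methanolysis may lose H2O2 or stop at the bridged ketal. The fallback sets out from 13 and returns at 15 by a polar route. TBAF (THF, 0 °C) gives (2R,3S)-3-ethyl-1-[(2S,4S)-4-ethyl-2-methyloctyl]cyclobutane-1,2-diol F1. Pb(OAc)4 (CH2Cl2, 0 °C) cleaves the glycol to (2S,6S,8S)-2,8-diethyl-6-methyl-4-oxododecanal F2. H2O2 (50% aq., 1.5 equiv) with CSA in MeOH/CH2Cl2 then closes the keto aldehyde by twofold ionic peroxyketalisation to 15.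

Step 10 (C3 substitution). The very reactive bis-silyl ketene acetal may react with low facial discrimination, or TMSOTf may fragment the peroxide. The fallback sets out from 16 and returns at 20, using a less reactive and therefore more selective nucleophile. Allyltrimethylsilane with TMSOTf (cat., CH2Cl2, −78 °C; Sakurai-type allylation of the peroxycarbenium ion) gives (3S,4S,6R)-4,6-diethyl-6-[(2S,4S)-4-ethyl-2-methyloctyl]-3-(prop-2-en-1-yl)-1,2-dioxane F5. O3 (CH2Cl2, −78 °C) then Me2S gives 2-[(3S,4S,6R)-4,6-diethyl-6-[(2S,4S)-4-ethyl-2-methyloctyl]-1,2-dioxan-3-yl]acetaldehyde F6. Pinnick oxidation (NaClO2, NaH2PO4, 2-methylbut-2-ene, t-BuOH/H2O) gives 20.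

**Further compounds**
F1 | step 7 | (2R,3S)-3-ethyl-1-[(2S,4S)-4-ethyl-2-methyloctyl]cyclobutane-1,2-diol (C1 epimers) | CCCC[C@H](CC)C[C@H](C)CC1(O)C[C@H](CC)[C@H]1O
F2 | step 7 | (2S,6S,8S)-2,8-diethyl-6-methyl-4-oxododecanal | CCCC[C@H](CC)C[C@H](C)CC(=O)C[C@H](CC)C=O
F3 | step 8 | 2-[(3R,4S,6R)-4-ethyl-6-[(2S,4S)-4-ethyl-2-methyloctyl]-3-methoxy-1,2-dioxan-6-yl]acetaldehyde | CCCC[C@H](CC)C[C@H](C)C[C@]1(CC=O)C[C@H](CC)[C@H](OC)OO1
F4 | step 8 | N'-{2-[(3R,4S,6R)-4-ethyl-6-[(2S,4S)-4-ethyl-2-methyloctyl]-3-methoxy-1,2-dioxan-6-yl]ethylidene}-4-methylbenzenesulfonohydrazide | CCCC[C@H](CC)C[C@H](C)C[C@]1(CC=NNS(=O)(=O)c2ccc(C)cc2)C[C@H](CC)[C@H](OC)OO1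
F5 | step 10 | (3S,4S,6R)-4,6-diethyl-6-[(2S,4S)-4-ethyl-2-methyloctyl]-3-(prop-2-en-1-yl)-1,2-dioxane | CCCC[C@H](CC)C[C@H](C)C[C@]1(CC)C[C@H](CC)[C@H](CC=C)OO1
F6 | step 10 | 2-[(3S,4S,6R)-4,6-diethyl-6-[(2S,4S)-4-ethyl-2-methyloctyl]-1,2-dioxan-3-yl]acetaldehyde | CCCC[C@H](CC)C[C@H](C)C[C@]1(CC)C[C@H](CC)[C@H](CC=O)OO1
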